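## Retrosynthetic overview

1. Target 41 ⇐ lactol 40 by carbonyl reduction, which frees C15–OH and C6–OH last. The acrylic acid comes from a C12 aldehyde (Mannich methylenation, Pinnick oxidation) and the C8 ester from acylation with (Z)-4-acetoxy-2-methylbut-2-enoic acid 32.
2. The C8 alcohol ⇐ C8 ketone (hydride from the α face) ⇐ hydroboration of a C7-vinyl C7=C8 diene ⇐ C7 ketone 12 (vinyl addition, dehydration).
3. C6–O and C15 come from the cis-fused lactone 11, made by epoxide-opening lactonization of cyclohexenylacetate 8. The C10 vinyl comes from a masked aldehyde.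
4. 8 ⇐ Johnson–Claisen rearrangement of allylic alcohol 6 (relay C7 → C5) ⇐ ketoreductase reduction of enone 5 ⇐ catalytic asymmetric Diels–Alder reaction of methacrolein (sets C10).
5. Ring order: the cyclohexane ring is formed first (step 1); the fused lactone/lactol ring (step 6) is temporary and is opened in step 27.

Convention for names: ring carbons keep elemane numbers. C10 is the quaternary carbon with methyl C14 and the one-carbon unit C1 (later the C1=C2 vinyl); C9 is CH2; C8, C7, C6, C5 follow round the ring. C5 carries C4 (with C3 and C15); C7 carries C11 (with C13 and C12). β is the ring face that carries C1, α the face that carries C14.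

The enantiomer of the catalyst in step 1 is chosen so that the (S) aldehyde 4 is formed.

## Route

Step 1
Reactants: 1 (E)-3-(tert-butyldimethylsilyloxy)-N,N-dimethylbuta-1,3-dien-1-amine; 2 methacrolein
Product: 4 (S)-1-methyl-4-oxocyclohex-2-ene-1-carbaldehyde, via endo cycloadduct 3 (not isolated)
Conditions: [(salen)Cr]SbF6 5 mol% (whichever enantiomer leads to (S)-4; salen = N,N′-bis(3,5-di-tert-butylsalicylidene)-trans-cyclohexane-1,2-diamine dianion), 4 Å MS, CH2Cl2, −40 °C; then 1 M HCl, THF, 0 °C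
Reagents that add atoms: none
Why: Catalytic asymmetric Diels–Alder reaction in which the chiral trivalent chromium Lewis acid binds methacrolein and blocks one face, so the amine-bearing diene terminus bonds to the α-carbon (ortho rule) and the quaternary C10 is set as S, after which acid hydrolyses the silyl enol ether and eliminates dimethylamine to the enone.

Step 2
Reactants: 4 (S)-1-methyl-4-oxocyclohex-2-ene-1-carbaldehyde
Product: 5 (S)-4-(dimethoxymethyl)-4-methylcyclohex-2-en-1-one
Conditions: HC(OMe)3, MeOH, PPTS (cat.), rt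
Reagents that add atoms: trimethyl orthoformate, COC(OC)OC
Why: Acid-catalysed acetalization is chemoselective for the aldehyde over the conjugated ketone and masks C1 until step 12.

Step 3
Reactants: 5 (S)-4-(dimethoxymethyl)-4-methylcyclohex-2-en-1-one
Product: 6 (1R,4S)-4-(dimethoxymethyl)-4-methylcyclohex-2-en-1-ol
Conditions: ketoreductase (R-selective, NADPH-dependent), NADP+ (cat.), Me2CHOH (10% v/v), phosphate buffer pH 7.0, 30 °C
Reagents that add atoms: none
Why: Biocatalytic carbonyl reduction in which the ketoreductase delivers hydride to one face of the enone C=O under enzyme control, giving the (1R) allylic alcohol with OH cis to CH(OMe)2 (new stereocentre C7), while any minor enantiomer of 5 ends up as the separable trans diastereomer.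

Step 4
Reactants: 6 (1R,4S)-4-(dimethoxymethyl)-4-methylcyclohex-2-en-1-ol
Product: 8 methyl 2-[(1R,6S)-6-(dimethoxymethyl)-6-methylcyclohex-2-en-1-yl]acetate, via ketene acetal 7 (not isolated)
Conditions: MeC(OMe)3, EtCO2H (cat.), xylene, 140 °C, MeOH distilled off
Reagents that add atoms: trimethyl orthoacetate, CC(OC)(OC)OC
Why: Johnson–Claisen rearrangement in which the ketene acetal undergoes a suprafacial [3,3] shift that transfers the C7–O stereocentre to the new C5–C4 bond on the same (β) face, cis to C1.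

Step 5
Reactants: 8 methyl 2-[(1R,6S)-6-(dimethoxymethyl)-6-methylcyclohex-2-en-1-yl]acetate
Product: 9 6α,7α-epoxy ester (epoxide of 8 on the face opposite both β substituents)
Conditions: mCPBA, NaHCO3, CH2Cl2, 0 °C
Reagents that add atoms: 3-chloroperbenzoic acid, OOC(=O)c1cccc(Cl)c1
Why: Prilezhaev epoxidation of the only alkene from the α face, anti to the β-oriented C5 side chain and C10 acetal, places the epoxide trans to the side chain.

Step 6
Reactants: 9 6α,7α-epoxy ester
Product: 11 7α-hydroxy 15,6β-lactone, via epoxy acid 10 (not isolated)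
Conditions: LiOH, THF/H2O, rt; then 1 M HCl to pH 4, 0 °C to rt
Reagents that add atoms: lithium hydroxide, [Li+].[OH-]
Why: Saponification then intramolecular 5-exo epoxide opening by the carboxylic acid (SN2, inversion at C6) gives the cis-fused γ-lactone, so C6–O is β and the C7 hydroxyl α.

Step 7
Reactants: 11 7α-hydroxy 15,6β-lactone
Product: 12 7-oxo 15,6β-lactone
Conditions: Dess–Martin periodinane, NaHCO3, CH2Cl2, rt
Reagents that add atoms: none
Why: Dess–Martin oxidation converts the secondary alcohol into the C7 ketone under buffered conditions that do not epimerize C6.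

Step 8
Reactants: 12 7-oxo 15,6β-lactone
Product: 13 7β-hydroxy-7α-vinyl 15,6β-lactone
Conditions: CH2=CHMgBr, CeCl3, THF, −78 °C
Reagents that add atoms: vinylmagnesium bromide, C=C[Mg]Br
Why: Organocerium 1,2-addition is chemoselective for the ketone over the lactone and suppresses enolization; the new C7 centre (vinyl from the open α face) is removed in the next step.

Step 9
Reactants: 13 7β-hydroxy-7α-vinyl 15,6β-lactone
Product: 14 7-vinyl-7(8)-ene 15,6β-lactone (conjugated diene)
Conditions: Burgess reagent (MeO2C–N–SO2–NEt3 inner salt), toluene, 60 °C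
Reagents that add atoms: none
Why: Burgess dehydration (syn elimination) can only use the C8 hydrogen syn to the 7β-hydroxyl, giving the conjugated C7=C8 diene without touching C6.

Step 10
Reactants: 14 7-vinyl-7(8)-ene 15,6β-lactone
Product: 17 8α,12-diol 15,6β-lactone (H-7α), via alkyl-9-BBN adduct 15 (not isolated), via C8 alkylborane 16 (not isolated)
Conditions: 9-BBN (1.2 equiv), THF, 0 °C to rt; BH3·SMe2 (1.5 equiv), 0 °C; NaBO3·4H2O, THF/H2O, rt
Reagents that add atoms: sodium perborate, [Na+].[Na+].O[B-]1(O)OO[B-](O)(O)OO1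
Why: Hydroboration–oxidation in two stages, in which 9-BBN takes only the monosubstituted alkene (boron at C12) and borane then adds syn to the trisubstituted ring alkene from the α face, anti to the allylic C6–O bond and the β-fused lactone, placing H-7 α (side chain β) and the C8 hydroxyl α.

Step 11
Reactants: 17 8α,12-diol 15,6β-lactone
Product: 18 12-O-TBDPS 8α-hydroxy 15,6β-lactone
Conditions: t-BuPh2SiCl, imidazole, CH2Cl2, 0 °C
Reagents that add atoms: tert-butyl(chloro)diphenylsilane, CC(C)(C)[Si](Cl)(c1ccccc1)c1ccccc1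
Why: Silylation with the bulky chlorosilane is selective for the primary C12 hydroxyl over the hindered secondary C8 hydroxyl.

Step 12
Reactants: 18 12-O-TBDPS 8α-hydroxy 15,6β-lactone
Product: 19 C1 aldehyde (12-O-TBDPS 8α-hydroxy 15,6β-lactone)
Conditions: TsOH·H2O (cat.), acetone/H2O, rt
Reagents that add atoms: water, O
Why: Acid-catalysed acetal hydrolysis frees the C1 aldehyde, which cannot form a hemiacetal because the C8 hydroxyl is still on the opposite (α) face.

Step 13
Reactants: 19 C1 aldehyde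
Product: 20 10β-vinyl 12-O-TBDPS 8α-hydroxy 15,6β-lactone
Conditions: Ph3PCH3Br, KN(SiMe3)2, THF, 0 °C to rt
Reagents that add atoms: methyltriphenylphosphonium bromide, C[P+](c1ccccc1)(c1ccccc1)c1ccccc1.[Br-]
Why: Wittig methylenation converts the neopentyl aldehyde into the C10 vinyl group without affecting any stereocentre.

Step 14
Reactants: 20 10β-vinyl 12-O-TBDPS 8α-hydroxy 15,6β-lactone
Product: 23 α-methylene lactone (C4=C3 exocyclic), via Mannich base 21 (not isolated), via methiodide 22 (not isolated)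
Conditions: LiN(CHMe2)2 (2.5 equiv), THF, −78 °C; Me2N=CH2 I; then MeI, MeOH; then NaHCO3 (aq), CH2Cl2
Reagents that add atoms: Eschenmoser's salt (N,N-dimethylmethyleneiminium iodide), C=[N+](C)C.[I-]
Why: α-Methylenation of the lactone by enolate Mannich reaction with Eschenmoser's salt, N-methylation and Hofmann-type elimination installs C3 as the exocyclic methylene.

Step 15
Reactants: 23 α-methylene lactone
Product: 25 15-O-methyl lactol acetal (8α-OH), via lactol 24 (not isolated)
Conditions: (Me2CHCH2)2AlH (3 equiv), CH2Cl2, −78 °C; then MeOH, PPTS, rt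
Reagents that add atoms: methanol, CO
Why: Partial reduction of the lactone to the lactol followed by acid-catalysed acetalization locks C15 and O6 as a cyclic methyl acetal (anomeric mixture), the 8α-hydroxyl being unable to reach C15.

Step 16
Reactants: 25 15-O-methyl lactol acetal (8α-OH)
Product: 26 8-ketone
Conditions: Dess–Martin periodinane, NaHCO3, CH2Cl2, rt
Reagents that add atoms: none
Why: Dess–Martin oxidation gives the C8 ketone, and the adjacent C7 centre carries its side chain equatorially and is stable under the buffered conditions.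

Step 17
Reactants: 26 8-ketone
Product: 27 8β-alcohol
Conditions: LiBH(CHMeEt)3, THF, −78 °C; NaHCO3 work-up, Et3N-treated silica
Reagents that add atoms: none
Why: Bulky-hydride reduction in which LiBH(CHMeEt)3 attacks the C8 carbonyl equatorially from the α face (the β face is blocked by the axial C10 vinyl and C6–O groups), giving the axial 8β alcohol cis to the C7 side chain.

Step 18
Reactants: 28 3-methylfuran-2(5H)-one
Product: 30 4-methoxybenzyl (Z)-4-hydroxy-2-methylbut-2-enoate, via potassium carboxylate 29 (not isolated)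
Conditions: KOH (1 equiv), MeOH/H2O, rt; evaporate; 4-MeOC6H4CH2Cl, DMF, rt
Reagents that add atoms: potassium hydroxide, [K+].[OH-]; 4-methoxybenzyl chloride, COc1ccc(CCl)cc1
Why: Saponification of the butenolide followed by carboxylate O-alkylation gives the hydroxy ester with the Z geometry fixed by the ring of 28.

Step 19
Reactants: 30 4-methoxybenzyl (Z)-4-hydroxy-2-methylbut-2-enoate
Product: 31 4-methoxybenzyl (Z)-4-acetoxy-2-methylbut-2-enoate
Conditions: Ac2O, pyridine, DMAP (cat.), CH2Cl2, 0 °C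
Reagents that add atoms: acetic anhydride, CC(=O)OC(C)=O
Why: Acetylation of the primary allylic hydroxyl outruns relactonization.

Step 20
Reactants: 31 4-methoxybenzyl (Z)-4-acetoxy-2-methylbut-2-enoate
Product: 32 (Z)-4-acetoxy-2-methylbut-2-enoic acid
Conditions: CF3CO2H, anisole, CH2Cl2, 0 °C
Reagents that add atoms: none
Why: Acidolysis of the 4-methoxybenzyl ester (cation trapped by anisole) frees the acid without touching the acetate or the Z alkene.

Step 21
Reactants: 27 8β-alcohol; 32 (Z)-4-acetoxy-2-methylbut-2-enoic acid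
Product: 34 8β-O-[(Z)-4-acetoxy-2-methylbut-2-enoyl] ester, via mixed anhydride 33 (not isolated)
Conditions: 2,4,6-Cl3C6H2COCl, Et3N, toluene, rt; then 27, DMAP, toluene, 60 °C
Reagents that add atoms: none
Why: Yamaguchi esterification via the mixed 2,4,6-trichlorobenzoic anhydride acylates the hindered axial C8 hydroxyl with retention at C8 and without Z to E isomerization of the enoate.

Step 22
Reactants: 34 8β-O-acyl 12-O-TBDPS compound
Product: 35 12-alcohol
Conditions: Bu4NF, AcOH (1:1), THF, rt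
Reagents that add atoms: none
Why: Buffered fluoride desilylation frees the C12 hydroxyl while leaving the three esters and the acetal intact.

Step 23
Reactants: 35 12-alcohol
Product: 36 12-aldehyde
Conditions: Dess–Martin periodinane, NaHCO3, CH2Cl2, 0 °C
Reagents that add atoms: none
Why: Dess–Martin oxidation of the primary alcohol stops at the aldehyde.

Step 24
Reactants: 36 12-aldehyde
Product: 38 11(13)-en-12-al, via amino aldehyde 37 (not isolated)
Conditions: Me2N=CH2 I, Et3N, CH2Cl2, rt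
Reagents that add atoms: Eschenmoser's salt (N,N-dimethylmethyleneiminium iodide), C=[N+](C)C.[I-]
Why: Mannich α-methylenation of the aldehyde with Eschenmoser's salt followed by amine elimination installs the C11=C13 methylene.

Step 25
Reactants: 38 11(13)-en-12-al
Product: 39 11(13)-en-12-oic acid
Conditions: NaClO2, NaH2PO4, 2-methylbut-2-ene, t-BuOH/H2O, 0 °C
Reagents that add atoms: sodium chlorite, [Na+].[O-]Cl=O
Why: Pinnick oxidation converts the enal into the acrylic acid without affecting alkenes (hypochlorite is scavenged) or esters.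

Step 26
Reactants: 39 11(13)-en-12-oic acid (15-O-methyl acetal)
Product: 40 15,6β-lactol acid
Conditions: AcOH/THF/H2O (2:1:1), rt
Reagents that add atoms: water, O
Why: Mild acid hydrolysis of the allylic cyclic acetal gives the lactol while O6 stays tied up, so the acid cannot lactonize.

Step 27
Reactants: 40 15,6β-lactol acid
Product: 41 2-[(1S,2S,3R,4R,6R)-6-{[(2Z)-4-acetoxy-2-methylbut-2-enoyl]oxy}-4-ethenyl-2-hydroxy-3-(3-hydroxyprop-1-en-2-yl)-4-methylcyclohexyl]prop-2-enoic acid
Conditions: NaBH4, CeCl3·7H2O, MeOH, −20 °C; pH 5 phosphate work-up, cold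
Reagents that add atoms: none
Why: Luche reduction of the open hydroxy-enal form of the lactol (1,2-selective) releases the C15 allylic alcohol and the C6 hydroxyl near neutral pH, leaving esters, acid and all stereocentres untouched.

## Compound list

1 | (E)-3-(tert-butyldimethylsilyloxy)-N,N-dimethylbuta-1,3-dien-1-amine | CN(C)/C=C/C(=C)O[Si](C)(C)C(C)(C)C | starting material
2 | methacrolein (2-methylprop-2-enal) | CC(=C)C=O | starting material
3 | endo cycloadduct, 4-(tert-butyldimethylsilyloxy)-2-(dimethylamino)-1-methylcyclohex-3-ene-1-carbaldehyde, NMe2 cis to CHO (formed in the flask) | O=C[C@@]1(C)CCC(O[Si](C)(C)C(C)(C)C)=C[C@H]1N(C)C | intermediate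
4 | (S)-1-methyl-4-oxocyclohex-2-ene-1-carbaldehyde | O=C[C@@]1(C)CCC(=O)C=C1 | intermediate
5 | (S)-4-(dimethoxymethyl)-4-methylcyclohex-2-en-1-one | COC(OC)[C@@]1(C)CCC(=O)C=C1 | intermediate
6 | (1R,4S)-4-(dimethoxymethyl)-4-methylcyclohex-2-en-1-ol (OH cis to CH(OMe)2) | COC(OC)[C@@]1(C)CC[C@@H](O)C=C1 | intermediate
7 | ketene acetal, (3S,6R)-3-(dimethoxymethyl)-6-[(1-methoxyethenyl)oxy]-3-methylcyclohex-1-ene (formed in the flask) | COC(OC)[C@@]1(C)CC[C@@H](OC(=C)OC)C=C1 | intermediate
8 | methyl 2-[(1R,6S)-6-(dimethoxymethyl)-6-methylcyclohex-2-en-1-yl]acetate (CH2CO2Me cis to CH(OMe)2) | COC(OC)[C@@]1(C)CCC=C[C@H]1CC(=O)OC | intermediate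
9 | 6α,7α-epoxy ester: methyl 2-[6-(dimethoxymethyl)-6-methyl-2,3-epoxycyclohexyl]acetate, epoxide trans to CH2CO2Me and CH(OMe)2 | COC(OC)[C@@]1(C)CC[C@@H]2O[C@@H]2[C@H]1CC(=O)OC | intermediate
10 | epoxy acid, free acid of 9 (formed in the flask) | COC(OC)[C@@]1(C)CC[C@@H]2O[C@@H]2[C@H]1CC(=O)O | intermediate
11 | 7α-hydroxy 15,6β-lactone: cis-fused 4-(dimethoxymethyl)-7-hydroxy-4-methylhexahydro-1-benzofuran-2(3H)-one, CH(OMe)2 cis to C3, OH trans to O1 | COC(OC)[C@@]1(C)CC[C@H](O)[C@H]2OC(=O)C[C@H]21 | intermediate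
12 | 7-oxo 15,6β-lactone: cis-fused 4-(dimethoxymethyl)-4-methyltetrahydro-1-benzofuran-2,7(3H,7aH)-dione | COC(OC)[C@@]1(C)CCC(=O)[C@H]2OC(=O)C[C@H]21 | intermediate
13 | 7β-hydroxy-7α-vinyl 15,6β-lactone | COC(OC)[C@@]1(C)CC[C@](O)(C=C)[C@H]2OC(=O)C[C@H]21 | intermediate
14 | 7-vinyl-7(8)-ene 15,6β-lactone (C11=C12 vinyl on C7, ring alkene C7=C8) | COC(OC)[C@@]1(C)CC=C(C=C)[C@H]2OC(=O)C[C@H]21 | intermediate
15 | alkyl-9-BBN adduct, boron on C12 (formed in the flask) | COC(OC)[C@@]1(C)CC=C(CCB3C4CCCC3CCC4)[C@H]2OC(=O)C[C@H]21 | intermediate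
16 | C8 alkylborane, 8α-BH2, H-7α (formed in the flask) | COC(OC)[C@@]1(C)C[C@H]([BH2])[C@@H](CCB3C4CCCC3CCC4)[C@H]2OC(=O)C[C@H]21 | intermediate
17 | 8α,12-diol 15,6β-lactone, C7 side chain β | COC(OC)[C@@]1(C)C[C@H](O)[C@@H](CCO)[C@H]2OC(=O)C[C@H]21 | intermediate
18 | 12-O-tert-butyldiphenylsilyl 8α-hydroxy 15,6β-lactone | COC(OC)[C@@]1(C)C[C@H](O)[C@@H](CCO[Si](c3ccccc3)(c3ccccc3)C(C)(C)C)[C@H]2OC(=O)C[C@H]21 | intermediate
19 | C1 aldehyde of 18 (10β-formyl) | O=C[C@@]1(C)C[C@H](O)[C@@H](CCO[Si](c3ccccc3)(c3ccccc3)C(C)(C)C)[C@H]2OC(=O)C[C@H]21 | intermediate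
20 | 10β-vinyl 12-O-TBDPS 8α-hydroxy 15,6β-lactone | C=C[C@@]1(C)C[C@H](O)[C@@H](CCO[Si](c3ccccc3)(c3ccccc3)C(C)(C)C)[C@H]2OC(=O)C[C@H]21 | intermediate
21 | Mannich base, 4-(dimethylaminomethyl) lactone (formed in the flask) | C=C[C@@]1(C)C[C@H](O)[C@@H](CCO[Si](c3ccccc3)(c3ccccc3)C(C)(C)C)[C@H]2OC(=O)C(CN(C)C)[C@H]21 | intermediate
22 | methiodide of 21 (formed in the flask) | C=C[C@@]1(C)C[C@H](O)[C@@H](CCO[Si](c3ccccc3)(c3ccccc3)C(C)(C)C)[C@H]2OC(=O)C(C[N+](C)(C)C)[C@H]21.[I-] | intermediate
23 | α-methylene lactone, C4=C3 exocyclic, 8α-OH | C=C[C@@]1(C)C[C@H](O)[C@@H](CCO[Si](c3ccccc3)(c3ccccc3)C(C)(C)C)[C@H]2OC(=O)C(=C)[C@H]21 | intermediate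
24 | α-methylene lactol, C15 hemiacetal to O6 (formed in the flask) | C=C[C@@]1(C)C[C@H](O)[C@@H](CCO[Si](c3ccccc3)(c3ccccc3)C(C)(C)C)[C@H]2OC(O)C(=C)[C@H]21 | intermediate
25 | 15-O-methyl lactol acetal (anomeric mixture), 8α-OH | C=C[C@@]1(C)C[C@H](O)[C@@H](CCO[Si](c3ccccc3)(c3ccccc3)C(C)(C)C)[C@H]2OC(OC)C(=C)[C@H]21 | intermediate
26 | 8-ketone of 25 | C=C[C@@]1(C)CC(=O)[C@@H](CCO[Si](c3ccccc3)(c3ccccc3)C(C)(C)C)[C@H]2OC(OC)C(=C)[C@H]21 | intermediate
27 | 8β-alcohol (8-epimer of 25) | C=C[C@@]1(C)C[C@@H](O)[C@@H](CCO[Si](c3ccccc3)(c3ccccc3)C(C)(C)C)[C@H]2OC(OC)C(=C)[C@H]21 | intermediate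
28 | 3-methylfuran-2(5H)-one | CC1=CCOC1=O | starting material
29 | potassium (Z)-4-hydroxy-2-methylbut-2-enoate (formed in the flask) | [K+].[O-]C(=O)/C(C)=C\CO | intermediate
30 | 4-methoxybenzyl (Z)-4-hydroxy-2-methylbut-2-enoate | COc1ccc(COC(=O)/C(C)=C\CO)cc1 | intermediate
31 | 4-methoxybenzyl (Z)-4-acetoxy-2-methylbut-2-enoate | COc1ccc(COC(=O)/C(C)=C\COC(C)=O)cc1 | intermediate
32 | (Z)-4-acetoxy-2-methylbut-2-enoic acid | OC(=O)/C(C)=C\COC(C)=O | intermediate
33 | (Z)-4-acetoxy-2-methylbut-2-enoic 2,4,6-trichlorobenzoic anhydride (formed in the flask) | O=C(OC(=O)/C(C)=C\COC(C)=O)c1c(Cl)cc(Cl)cc1Cl | intermediate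
34 | 8β-O-[(Z)-4-acetoxy-2-methylbut-2-enoyl] 12-O-TBDPS 15-O-methyl lactol acetal | C=C[C@@]1(C)C[C@@H](OC(=O)/C(C)=C\COC(C)=O)[C@@H](CCO[Si](c3ccccc3)(c3ccccc3)C(C)(C)C)[C@H]2OC(OC)C(=C)[C@H]21 | intermediate
35 | 12-alcohol | C=C[C@@]1(C)C[C@@H](OC(=O)/C(C)=C\COC(C)=O)[C@@H](CCO)[C@H]2OC(OC)C(=C)[C@H]21 | intermediate
36 | 12-aldehyde | C=C[C@@]1(C)C[C@@H](OC(=O)/C(C)=C\COC(C)=O)[C@@H](CC=O)[C@H]2OC(OC)C(=C)[C@H]21 | intermediate
37 | amino aldehyde, 11-(dimethylaminomethyl)-12-al (formed in the flask) | C=C[C@@]1(C)C[C@@H](OC(=O)/C(C)=C\COC(C)=O)[C@@H](C(CN(C)C)C=O)[C@H]2OC(OC)C(=C)[C@H]21 | intermediate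
38 | 11(13)-en-12-al | C=C[C@@]1(C)C[C@@H](OC(=O)/C(C)=C\COC(C)=O)[C@@H](C(=C)C=O)[C@H]2OC(OC)C(=C)[C@H]21 | intermediate
39 | 11(13)-en-12-oic acid, 15-O-methyl lactol acetal | C=C[C@@]1(C)C[C@@H](OC(=O)/C(C)=C\COC(C)=O)[C@@H](C(=C)C(=O)O)[C@H]2OC(OC)C(=C)[C@H]21 | intermediate
40 | 15,6β-lactol acid | C=C[C@@]1(C)C[C@@H](OC(=O)/C(C)=C\COC(C)=O)[C@@H](C(=C)C(=O)O)[C@H]2OC(O)C(=C)[C@H]21 | intermediate
41 | 2-[(1S,2S,3R,4R,6R)-6-{[(2Z)-4-acetoxy-2-methylbut-2-enoyl]oxy}-4-ethenyl-2-hydroxy-3-(3-hydroxyprop-1-en-2-yl)-4-methylcyclohexyl]prop-2-enoic acid (elemane numbering 5R,6S,7S,8R,10R) | C=C[C@@]1(C)C[C@@H](OC(=O)/C(C)=C\COC(C)=O)[C@@H](C(=C)C(=O)O)[C@@H](O)[C@H]1C(=C)CO | target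

## Step count and weak points

Total: 27 steps. Longest linear sequence: 24 steps (steps 1–17 and 21–27); the side-chain acid 32 takes 3 steps (18–20).

Steps most likely to fail:

Step 5 (face selectivity of the epoxidation; only the α-epoxide can lactonize). The fallback sets out from 8 and comes back at 12. Saponification (LiOH, THF/H2O) gives the carboxylic acid F1. Iodolactonization (I2, NaHCO3, MeCN/H2O, 0 °C) is a stereospecific anti addition and gives the cis-fused iodolactone F2 with C6–O β and iodine 7α. Radical hydroxylation (Bu3SnH, air, toluene; then PPh3) replaces iodine by OH and gives 11 together with its 7β-hydroxy epimer F3. Dess–Martin oxidation of the mixture converges on ketone 12.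

Step 9 (regiochemistry of the dehydration, possible allylic rearrangement). The fallback sets out from 12, skips 13 and comes back at 14. Kinetic deprotonation at C8 and trapping (KN(SiMe3)2, PhNTf2, THF, −78 °C) give the enol triflate F4. Stille coupling with tributyl(vinyl)stannane (Pd(PPh3)4, LiCl, THF, 50 °C) gives diene 14.

Step 21 (acylation of the hindered axial C8 hydroxyl, Z integrity of the acid). The fallback sets out from 27 and comes back at 34. Esterification with 2-[bis(2,2,2-trifluoroethoxy)phosphoryl]propanoic acid (DCC, DMAP, CH2Cl2) gives the phosphonate ester F5. Still–Gennari olefination with 2-oxoethyl acetate (KN(SiMe3)2, 18-crown-6, THF, −78 °C) builds the (Z)-enoate on the ring and gives 34.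

## Further compounds

F1 | step 5 | 2-[(1R,6S)-6-(dimethoxymethyl)-6-methylcyclohex-2-en-1-yl]acetic acid | COC(OC)[C@@]1(C)CCC=C[C@H]1CC(=O)O
F2 | step 5 | 7α-iodo 15,6β-lactone (cis-fused 4-(dimethoxymethyl)-7-iodo-4-methylhexahydro-1-benzofuran-2(3H)-one, iodine trans to O1) | COC(OC)[C@@]1(C)CC[C@H](I)[C@H]2OC(=O)C[C@H]21
F3 | step 5 | 7β-hydroxy 15,6β-lactone (7-epimer of 11) | COC(OC)[C@@]1(C)CC[C@@H](O)[C@H]2OC(=O)C[C@H]21
F4 | step 9 | 7-(trifluoromethanesulfonyloxy)-7(8)-ene 15,6β-lactone (enol triflate of 12) | COC(OC)[C@@]1(C)CC=C(OS(=O)(=O)C(F)(F)F)[C@H]2OC(=O)C[C@H]21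
F5 | step 21 | 8β-O-{2-[bis(2,2,2-trifluoroethoxy)phosphoryl]propanoyl} ester of 27 | C=C[C@@]1(C)C[C@@H](OC(=O)C(C)P(=O)(OCC(F)(F)F)OCC(F)(F)F)[C@@H](CCO[Si](c3ccccc3)(c3ccccc3)C(C)(C)C)[C@H]2OC(OC)C(=C)[C@H]21
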